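**Plan**

Retrosynthesis: the C5 angelate is removed first, then the lactone (C12–O6 and C11–C12, by carbonylation of a C11 vinyl triflate). C8–OH goes back to a C8 ketone and then to a C7=C8 enoate, which is the opened form of a C5–O–C8 ether bridge. The crotonoyl group is cut at C1–C15, and last C5–C6 and C7–C8 are cut in a (5+2) sense.
Forward: a furoate is turned into an acetoxypyranone, and its oxidopyrylium ylide adds to a chiral (E)-β-alkoxyacrylate, closing the seven-membered carbocycle as an 8-oxabicyclo[3.2.1]octenone. C10 and C1 are set on the bicycle, the bridge is opened by C7-enolate elimination, C8 is re-oxygenated, the α-methylene lactone is closed with Pd/CO, the angelate is attached, and the enone is unmasked last.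
Enabling feature: in the ring C1–C5–C6–C7–C8–C9–C10 the oxygens on C5 and C8 are cis and 1,4-related across C6–C7, and C6–O and C7–C11 are trans. The carbocycle is therefore an opened 8-oxabicyclo[3.2.1]octane built from a pyrylium ylide (C5, C1, C10, C9, C8 and the bridging O) and an E-alkene (C6, C7).
Stereochemistry: C5 and C6 come from the cycloaddition (endo alkoxy group, face set by a 1-phenylethyl ether, diastereomers separated). C10 and C1 come from exo-face hydrogenation and exo-face carbonyl addition on the bicycle. C7 and C8 are reset at the β-keto ester (C7 by equilibration trans to C6–O, C8 by chelation-controlled cis reduction). The E-crotonoyl geometry comes from allenyl ether hydrolysis and the Z-angelate from angelic acid.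

Key step: step 5

Remark: ring locants C1 and C5–C10 are those of the target, C11/C12/C13 are the lactone α-carbon, carbonyl and methylene, C15 is the side-chain carbon on C1, β is the ring face carrying the C5 oxygen (exo on the bicycle), and the C15 carbinol centre made in step 10 is assumed to serve as either epimer because step 24 oxidises it.

**Route**

Step 1
Reactants: 1 methyl 3-methylfuran-2-carboxylate
Product: 2 (3-methylfuran-2-yl)methanol
Conditions: LiAlH4, Et2O, 0 °C
Reagents that add atoms: none
Why: Hydride reduction of the ester with LiAlH4 should give the furfuryl alcohol needed for ring expansion, the furan ring being inert to the reagent.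

Step 2
Reactants: 2 (3-methylfuran-2-yl)methanol
Product: 3 6-hydroxy-4-methyl-2H-pyran-3(6H)-one
Conditions: NBS, NaHCO3, NaOAc, THF–H2O (4:1), 0 °C
Reagents that add atoms: water, O
Why: The Achmatowicz rearrangement (oxidation of the furan and hydrolytic ring expansion) should give the pyranone with the furan 3-methyl group at C4, the lactol centre being racemic and lost later.

Step 3
Reactants: 3 6-hydroxy-4-methyl-2H-pyran-3(6H)-one
Product: 4 6-acetoxy-4-methyl-2H-pyran-3(6H)-one
Conditions: Ac2O, pyridine, DMAP (cat.), CH2Cl2, 0 °C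
Reagents that add atoms: acetic anhydride, CC(=O)OC(C)=O
Why: O-Acylation of the lactol hydroxyl installs the acetate that is expelled when the ylide is formed.

Step 4
Reactants: 5 methyl propiolate; 6 1-phenylethanol (the antipode that gives (1S,5S,6S,7R)-9 in step 5)
Product: 7 methyl (E)-3-(1-phenylethoxy)acrylate
Conditions: N-methylmorpholine (cat.), CH2Cl2, rt
Reagents that add atoms: none
Why: Amine-catalysed oxa-Michael addition of the alcohol to the propiolate should give the (E)-β-alkoxyacrylate without touching the carbinol centre of the auxiliary.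

Step 5
Reactants: 4 6-acetoxy-4-methyl-2H-pyran-3(6H)-one; 7 methyl (E)-3-(1-phenylethoxy)acrylate
Product: 9 methyl (1S,5S,6S,7R)-3-methyl-2-oxo-7-(1-phenylethoxy)-8-oxabicyclo[3.2.1]oct-3-ene-6-carboxylate, via 4-methyl-3-oxidopyrylium 8 (not isolated)
Conditions: Et3N (1.5 equiv), 7 (3 equiv), CH2Cl2, rt, slow addition of 4; diastereomers separated on silica
Reagents that add atoms: none
Why: Triethylamine removes the C2 proton of 4 and acetate leaves, giving 4-methyl-3-oxidopyrylium 8, whose termini C2 and C6 add suprafacially across the alkene of 7 in a concerted, asynchronous (5+2) dipolar cycloaddition that forms C5–C6 and C7–C8. The closest known reactions are the additions of oxidopyrylium ylides from Achmatowicz-derived acetoxypyranones to acrylates and cinnamates. The seven-membered carbocycle closes by this two-bond intermolecular annulation (five ylide atoms plus two alkene carbons), while the oxygen bridge is the pyran oxygen already in place. The bridge makes the C5 and C8 oxygens cis, the E-alkene makes C6–O and C7–C11 trans, the alkoxy group is expected endo and the ester exo, and the absolute face is set by the 1-phenylethyl group, which in the s-cis enol ether conformer with its C–H in the alkene plane shields one face with phenyl so that the ylide adds from the methyl side, the hand of the auxiliary being chosen to give the (1S,5S,6S,7R) adduct. The step needs regio-, endo/exo- and facial selectivity: the ester polarises the alkene so that the ylide carbon next to the oxido group bonds to the alkoxy-bearing β-carbon as with acrylates, and minor isomers are removed by chromatography because the auxiliary makes all stereoisomers diastereomeric. An excess of 7 and slow addition of 4 keep ylide dimerisation down.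

Step 6
Reactants: 9 methyl (1S,5S,6S,7R)-3-methyl-2-oxo-7-(1-phenylethoxy)-8-oxabicyclo[3.2.1]oct-3-ene-6-carboxylate
Product: 10 methyl 7-endo-hydroxy-3-endo-methyl-2-oxo-8-oxabicyclo[3.2.1]octane-6-exo-carboxylate
Conditions: H2 (3 atm), Pd(OH)2/C, EtOAc–EtOH, rt
Reagents that add atoms: none
Why: Catalytic hydrogenation should add hydrogen to C9=C10 from the exo face (syn to the oxygen bridge, away from the two-carbon bridge and its endo oxygen), which puts the C10 methyl endo, and hydrogenolysis of the benzylic C–O bond in the same operation frees the C6 hydroxyl.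

Step 7
Reactants: 11 but-2-yn-1-ol
Product: 12 1-methoxybut-2-yne
Conditions: NaH, MeI, THF, 0 °C to rt
Reagents that add atoms: iodomethane, CI
Why: Williamson ether synthesis on the primary propargylic alkoxide.

Step 8
Reactants: 12 1-methoxybut-2-yne
Product: 13 1-methoxybuta-1,2-diene
Conditions: KOt-Bu (cat.), DMSO, 20 °C; distillation
Reagents that add atoms: none
Why: Base-catalysed prototropic propargyl-to-allenyl ether isomerisation, stopped at the 1-alkoxy-1,2-diene before it migrates further to the 1,3-diene.

Step 9
Reactants: 10 methyl 7-endo-hydroxy-3-endo-methyl-2-oxo-8-oxabicyclo[3.2.1]octane-6-exo-carboxylate; 13 1-methoxybuta-1,2-diene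
Product: 15 methyl 2-exo-[(E)-but-2-enoyl]-2-endo,7-endo-dihydroxy-3-endo-methyl-8-oxabicyclo[3.2.1]octane-6-exo-carboxylate, via allenyl ether adduct 14 (not isolated)
Conditions: 13 (3.5 equiv), n-BuLi (3.3 equiv), THF, −78 °C; then 10, −78 °C; then 1 M HCl, THF, 0 °C
Reagents that add atoms: water, O
Why: 1,2-Addition of the C1-lithiated alkoxyallene (a crotonoyl anion equivalent) to the α-alkoxy ketone should occur on the exo face, syn to the oxygen bridge and away from the endo C6 and C10 substituents, which sets C1 with the new carbon β and the hydroxyl α, and acid hydrolysis of the allenyl ether then gives the (E)-enone, the ester being far less electrophilic than the ketone at −78 °C.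

Step 10
Reactants: 15 methyl 2-exo-[(E)-but-2-enoyl]-2-endo,7-endo-dihydroxy-3-endo-methyl-8-oxabicyclo[3.2.1]octane-6-exo-carboxylate
Product: 16 methyl 2-endo,7-endo-dihydroxy-2-exo-[(E)-1-hydroxybut-2-enyl]-3-endo-methyl-8-oxabicyclo[3.2.1]octane-6-exo-carboxylate
Conditions: NaBH4, CeCl3·7H2O, MeOH, −78 °C
Reagents that add atoms: none
Why: Luche 1,2-reduction masks the enone as its allylic alcohol so that it survives the bases, nucleophiles and hydrides of steps 12–19, the new C15 centre being uncontrolled and inconsequential because step 24 removes it.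

Step 11
Reactants: 16 methyl 2-endo,7-endo-dihydroxy-2-exo-[(E)-1-hydroxybut-2-enyl]-3-endo-methyl-8-oxabicyclo[3.2.1]octane-6-exo-carboxylate
Product: 17 C1,C15-acetonide of 16 (spiro-dioxolane at C1 with C6–OH free)
Conditions: 2-methoxypropene, PPTS (cat.), CH2Cl2, 0 °C to rt
Reagents that add atoms: 2-methoxypropene, COC(C)=C
Why: Acid-catalysed ketalisation closes the five-membered dioxolane on the vicinal tertiary/secondary diol in preference to a six-membered ketal to C6–OH, which leaves C6–OH as the only free hydroxyl.

Step 12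
Reactants: 17 C1,C15-acetonide of 16 (spiro-dioxolane at C1 with C6–OH free)
Product: 18 methyl 5β,6α-dihydroxy-10α-methylcyclohept-7-ene-7-carboxylate carrying the C1(α-O),C15-acetonide
Conditions: LDA (2.5 equiv), THF, −78 to 0 °C; aq. NH4Cl
Reagents that add atoms: none
Why: β-Elimination (E1cB) from the C7 ester enolate should cleave the C8–O bond of the bridge and release the C5 alkoxide, as in base-induced openings of oxabicyclic esters, while the C6 oxygen is present as its lithium alkoxide (a β-hydroxy ester dianion) and cannot leave, so only C7=C8 is formed.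

Step 13
Reactants: 18 methyl 5β,6α-dihydroxy-10α-methylcyclohept-7-ene-7-carboxylate carrying the C1(α-O),C15-acetonide
Product: 19 5,6-bis(triethylsilyl) ether of 18
Conditions: TESOTf, 2,6-lutidine, CH2Cl2, −78 °C
Reagents that add atoms: triethylsilyl trifluoromethanesulfonate, CC[Si](CC)(CC)OS(=O)(=O)C(F)(F)F
Why: Silyl ether formation on the two secondary hydroxyls makes the later oxidation at C8 unambiguous and keeps both oxygens inert until step 20.

Step 14
Reactants: 19 5,6-bis(triethylsilyl) ether of 18
Product: 21 8-hydroxy ester of the 5,6-bis-TES series (C7/C8 epimer mixture), via C8 pinacolboronate 20 (not isolated)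
Conditions: CuCl (10 mol%), Xantphos (10 mol%), NaOt-Bu (20 mol%), B2pin2, MeOH, THF, rt; then NaBO3·4H2O, THF–H2O, rt
Reagents that add atoms: bis(pinacolato)diboron, CC1(C)OB(OC1(C)C)B1OC(C)(C)C(C)(C)O1 (boron of 20); sodium perborate, [Na+].[O-]OB=O (oxygen of 21)
Why: Copper-catalysed conjugate borylation of the enoate places boron on the β-carbon C8 and perborate oxidation of the C–B bond gives the β-hydroxy ester, whose C7 and C8 configurations need no control because steps 15 and 16 reset both.

Step 15
Reactants: 21 8-hydroxy ester of the 5,6-bis-TES series (C7/C8 epimer mixture)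
Product: 22 8-oxo-7β-methoxycarbonyl compound (β-keto ester) of the 5,6-bis-TES series
Conditions: Dess–Martin periodinane, NaHCO3, CH2Cl2, 0 °C to rt; used without delay
Reagents that add atoms: none
Why: Dess–Martin oxidation of the only free alcohol gives the β-keto ester, in which C7 equilibrates through the enol to the isomer with the ester trans to the C6 silyloxy group.

Step 16
Reactants: 22 8-oxo-7β-methoxycarbonyl compound (β-keto ester) of the 5,6-bis-TES series
Product: 23 8β-hydroxy-7β-methoxycarbonyl compound (7,8-cis) of the 5,6-bis-TES series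
Conditions: Zn(BH4)2, Et2O, −20 °C; aq. NH4Cl
Reagents that add atoms: none
Why: Chelation-controlled reduction of the β-keto ester with zinc borohydride delivers hydride to the zinc-bridged ketone from the side of C7–H, which gives the 7,8-cis hydroxy ester and so places C8–OH on the β face with C7 held trans to the C6 oxygen.

Step 17
Reactants: 23 8β-hydroxy-7β-methoxycarbonyl compound (7,8-cis) of the 5,6-bis-TES series
Product: 24 8-O-tert-butyldimethylsilyl ether of 23
Conditions: TBSOTf (1.2 equiv), 2,6-lutidine, CH2Cl2, −78 °C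
Reagents that add atoms: tert-butyldimethylsilyl trifluoromethanesulfonate, CC(C)(C)[Si](C)(C)OS(=O)(=O)C(F)(F)F
Why: Silyl ether formation at the only free hydroxyl blocks C8–OH so that the later carbonylative ring closure cannot involve it.

Step 18
Reactants: 24 8-O-tert-butyldimethylsilyl ether of 23
Product: 26 7β-acetyl compound (methyl ketone in place of the ester of 24), via Weinreb amide 25 (not isolated)
Conditions: MeNH(OMe)·HCl, i-PrMgCl, THF, −20 °C; then MeMgBr, −20 to 0 °C
Reagents that add atoms: N,O-dimethylhydroxylamine hydrochloride, CNOC.Cl (amide nitrogen of 25); methylmagnesium bromide, C[Mg]Br (methyl of 26)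
Why: One-pot conversion of the ester into the methyl ketone through the Weinreb amide formed in situ, whose chelated tetrahedral intermediate prevents a second addition of the Grignard reagent.

Step 19
Reactants: 26 7β-acetyl compound (methyl ketone in place of the ester of 24)
Product: 27 vinyl triflate (7β-[1-(trifluoromethylsulfonyloxy)ethenyl] compound)
Conditions: KHMDS (1.2 equiv), THF, −78 °C; PhNTf2; aq. NH4Cl
Reagents that add atoms: N-phenylbis(trifluoromethanesulfonimide), FC(F)(F)S(=O)(=O)N(c1ccccc1)S(=O)(=O)C(F)(F)F
Why: Kinetic deprotonation of the methyl ketone at the methyl group (not at the hindered C7–H, which would open β-elimination paths) and O-sulfonylation of the enolate should give the 1,1-disubstituted vinyl triflate.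

Step 20
Reactants: 27 vinyl triflate (7β-[1-(trifluoromethylsulfonyloxy)ethenyl] compound)
Product: 28 5β,6α-diol vinyl triflate (both triethylsilyl groups removed)
Conditions: HF·pyridine, pyridine, THF, 0 °C
Reagents that add atoms: none
Why: Buffered fluoride desilylation cleaves the two triethylsilyl ethers much faster than the tert-butyldimethylsilyl ether, and the acetonide and the vinyl triflate are stable to it.

Step 21
Reactants: 28 5β,6α-diol vinyl triflate (both triethylsilyl groups removed)
Product: 29 trans-fused α-methylene-γ-lactone (6α-O–C12 and 7β-C11) with 5β-OH and 8β-OTBS and the C1,C15-acetonide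
Conditions: Pd(PPh3)4 (10 mol%), CO (1 atm), i-Pr2NEt, MeCN, 50 °C
Reagents that add atoms: carbon monoxide, [C-]#[O+]
Why: Palladium-catalysed carbonylation of the vinyl triflate gives an acylpalladium species that the C6 hydroxyl captures intramolecularly (five-membered ring, favoured over the bridged six-membered alternative through C5–OH), closing the lactone as in carbonylative lactonisations of hydroxy vinyl halides and triflates.

Step 22
Reactants: 29 trans-fused α-methylene-γ-lactone (6α-O–C12 and 7β-C11) with 5β-OH and 8β-OTBS and the C1,C15-acetonide; 30 angelic acid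
Product: 31 5β-angelate of 29
Conditions: 30, 2,4,6-trichlorobenzoyl chloride, Et3N, toluene, rt; then 29, DMAP, toluene, 70 °C
Reagents that add atoms: none
Why: Yamaguchi esterification through the mixed 2,4,6-trichlorobenzoic anhydride should acylate the hindered C5 hydroxyl, the only free alcohol, without Z-to-E isomerisation of the angeloyl group.

Step 23
Reactants: 31 5β-angelate of 29
Product: 32 15-hydroxy compound (target with a C15 carbinol in place of the ketone; C15 epimers)
Conditions: 48% aq. HF, MeCN, 0 °C to rt
Reagents that add atoms: none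
Why: Aqueous acidic fluoride removes the silyl ether and hydrolyses the acetonide in one operation, conditions that the methylene lactone and the angelate tolerate.

Step 24
Reactants: 32 15-hydroxy compound (target with a C15 carbinol in place of the ketone; C15 epimers)
Product: 33 CNP0206014.2 (target)
Conditions: activated MnO2, CH2Cl2, rt
Reagents that add atoms: none
Why: Manganese dioxide oxidises only the allylic C15 alcohol, giving the (E)-crotonoyl ketone and leaving the saturated secondary C8 hydroxyl and the tertiary C1 hydroxyl untouched.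

**Compound list**

1 | methyl 3-methylfuran-2-carboxylate | COC(=O)c1occc1C | starting material
2 | (3-methylfuran-2-yl)methanol | OCc1occc1C | intermediate
3 | 6-hydroxy-4-methyl-2H-pyran-3(6H)-one (racemic lactol) | CC1=CC(O)OCC1=O | intermediate
4 | 6-acetoxy-4-methyl-2H-pyran-3(6H)-one (racemic) | CC1=CC(OC(C)=O)OCC1=O | intermediate
5 | methyl propiolate | COC(=O)C#C | starting material
6 | 1-phenylethanol (one enantiomer; hand of the auxiliary not drawn in 6, 7 or 9) | CC(O)c1ccccc1 | starting material
7 | methyl (E)-3-(1-phenylethoxy)acrylate | CC(O/C=C/C(=O)OC)c1ccccc1 | intermediate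
8 | 4-methyl-3-oxidopyrylium (4-methylpyrylium-3-olate, formed in situ) | Cc1cc[o+]cc1[O-] | intermediate
9 | methyl (1S,5S,6S,7R)-3-methyl-2-oxo-7-(1-phenylethoxy)-8-oxabicyclo[3.2.1]oct-3-ene-6-carboxylate (ester exo, ether endo) | CC(O[C@@H]1[C@@H](C(=O)OC)[C@@H]2C=C(C)C(=O)[C@H]1O2)c1ccccc1 | intermediate
10 | methyl 7-endo-hydroxy-3-endo-methyl-2-oxo-8-oxabicyclo[3.2.1]octane-6-exo-carboxylate | O[C@@H]1[C@@H](C(=O)OC)[C@@H]2C[C@H](C)C(=O)[C@H]1O2 | intermediate
11 | but-2-yn-1-ol | CC#CCO | starting material
12 | 1-methoxybut-2-yne | CC#CCOC | intermediate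
13 | 1-methoxybuta-1,2-diene (racemic allene) | CC=C=COC | intermediate
14 | methyl 2-endo,7-endo-dihydroxy-2-exo-(1-methoxybuta-1,2-dienyl)-3-endo-methyl-8-oxabicyclo[3.2.1]octane-6-exo-carboxylate (allenyl ether adduct, formed in situ) | O[C@@H]1[C@@H](C(=O)OC)[C@@H]2C[C@H](C)[C@@](O)(C(OC)=C=CC)[C@H]1O2 | intermediate
15 | methyl 2-exo-[(E)-but-2-enoyl]-2-endo,7-endo-dihydroxy-3-endo-methyl-8-oxabicyclo[3.2.1]octane-6-exo-carboxylate | O[C@@H]1[C@@H](C(=O)OC)[C@@H]2C[C@H](C)[C@@](O)(C(=O)/C=C/C)[C@H]1O2 | intermediate
16 | methyl 2-endo,7-endo-dihydroxy-2-exo-[(E)-1-hydroxybut-2-enyl]-3-endo-methyl-8-oxabicyclo[3.2.1]octane-6-exo-carboxylate (C15 epimers) | O[C@@H]1[C@@H](C(=O)OC)[C@@H]2C[C@H](C)[C@@](O)(C(O)/C=C/C)[C@H]1O2 | intermediate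
17 | C1,C15-acetonide of 16 (spiro-dioxolane at C1, C6–OH free) | O[C@@H]1[C@@H](C(=O)OC)[C@@H]2C[C@H](C)[C@@](OC(C)(C)O3)(C3/C=C/C)[C@H]1O2 | intermediate
18 | methyl 5β,6α-dihydroxy-10α-methylcyclohept-7-ene-7-carboxylate carrying the C1(α-O),C15-acetonide with the (E)-propenyl group on C15 | O[C@@H]1C(C(=O)OC)=CC[C@H](C)[C@@](OC(C)(C)O2)(C2/C=C/C)[C@H]1O | intermediate
19 | 5,6-bis(triethylsilyl) ether of 18 | CC[Si](CC)(CC)O[C@@H]1C(C(=O)OC)=CC[C@H](C)[C@@](OC(C)(C)O2)(C2/C=C/C)[C@H]1O[Si](CC)(CC)CC | intermediate
20 | C8 pinacolboronate of the saturated ester (C7/C8 epimers, formed in situ) | CC[Si](CC)(CC)O[C@@H]1C(C(=O)OC)C(B2OC(C)(C)C(C)(C)O2)C[C@H](C)[C@@](OC(C)(C)O3)(C3/C=C/C)[C@H]1O[Si](CC)(CC)CC | intermediate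
21 | 8-hydroxy ester of the 5,6-bis-TES series (C7/C8 epimers) | CC[Si](CC)(CC)O[C@@H]1C(C(=O)OC)C(O)C[C@H](C)[C@@](OC(C)(C)O2)(C2/C=C/C)[C@H]1O[Si](CC)(CC)CC | intermediate
22 | 8-oxo-7β-methoxycarbonyl compound (β-keto ester) | CC[Si](CC)(CC)O[C@@H]1[C@@H](C(=O)OC)C(=O)C[C@H](C)[C@@](OC(C)(C)O2)(C2/C=C/C)[C@H]1O[Si](CC)(CC)CC | intermediate
23 | 8β-hydroxy-7β-methoxycarbonyl compound (7,8-cis; 6,7-trans) | CC[Si](CC)(CC)O[C@@H]1[C@@H](C(=O)OC)[C@@H](O)C[C@H](C)[C@@](OC(C)(C)O2)(C2/C=C/C)[C@H]1O[Si](CC)(CC)CC | intermediate
24 | 8-O-tert-butyldimethylsilyl ether of 23 | CC[Si](CC)(CC)O[C@@H]1[C@@H](C(=O)OC)[C@@H](O[Si](C)(C)C(C)(C)C)C[C@H](C)[C@@](OC(C)(C)O2)(C2/C=C/C)[C@H]1O[Si](CC)(CC)CC | intermediate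
25 | Weinreb amide (7β-CON(OMe)Me, formed in situ) | CC[Si](CC)(CC)O[C@@H]1[C@@H](C(=O)N(C)OC)[C@@H](O[Si](C)(C)C(C)(C)C)C[C@H](C)[C@@](OC(C)(C)O2)(C2/C=C/C)[C@H]1O[Si](CC)(CC)CC | intermediate
26 | 7β-acetyl compound (methyl ketone) | CC[Si](CC)(CC)O[C@@H]1[C@@H](C(C)=O)[C@@H](O[Si](C)(C)C(C)(C)C)C[C@H](C)[C@@](OC(C)(C)O2)(C2/C=C/C)[C@H]1O[Si](CC)(CC)CC | intermediate
27 | vinyl triflate (7β-[1-(trifluoromethylsulfonyloxy)ethenyl]) | CC[Si](CC)(CC)O[C@@H]1[C@@H](C(=C)OS(=O)(=O)C(F)(F)F)[C@@H](O[Si](C)(C)C(C)(C)C)C[C@H](C)[C@@](OC(C)(C)O2)(C2/C=C/C)[C@H]1O[Si](CC)(CC)CC | intermediate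
28 | 5β,6α-diol vinyl triflate | O[C@@H]1[C@@H](C(=C)OS(=O)(=O)C(F)(F)F)[C@@H](O[Si](C)(C)C(C)(C)C)C[C@H](C)[C@@](OC(C)(C)O2)(C2/C=C/C)[C@H]1O | intermediate
29 | trans-fused α-methylene-γ-lactone with 5β-OH, 8β-OTBS and the C1,C15-acetonide | C=C1C(=O)O[C@@H]2[C@@H]1[C@@H](O[Si](C)(C)C(C)(C)C)C[C@H](C)[C@@](OC(C)(C)O3)(C3/C=C/C)[C@H]2O | intermediate
30 | angelic acid, (Z)-2-methylbut-2-enoic acid | C/C=C(/C)C(O)=O | starting material
31 | 5β-angelate of 29 | C=C1C(=O)O[C@@H]2[C@@H]1[C@@H](O[Si](C)(C)C(C)(C)C)C[C@H](C)[C@@](OC(C)(C)O3)(C3/C=C/C)[C@H]2OC(=O)/C(C)=C\C | intermediate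
32 | 15-hydroxy compound (C15 carbinol in place of the target ketone; C15 epimers) | C=C1C(=O)O[C@@H]2[C@@H]1[C@@H](O)C[C@H](C)[C@@](O)(C(O)/C=C/C)[C@H]2OC(=O)/C(C)=C\C | intermediate
33 | CNP0206014.2 | C=C1C(=O)O[C@@H]2[C@@H]1[C@@H](O)C[C@H](C)[C@@](O)(C(=O)/C=C/C)[C@H]2OC(=O)/C(C)=C\C | target

**Step count and risks**

Total step count: 24. Longest linear sequence: 21 steps (from 1 through steps 1–3, 5, 6 and 9–24).

Steps most likely to fail:

1. Step 5. The push–pull alkene may add more slowly than the ylide dimerises, and the remote auxiliary may discriminate the alkene faces and the endo/exo modes only weakly, so that the wanted diastereomer forms in a small share or cannot be separated. The fallback moves stereocontrol from the cycloaddition to a resolution. Starting again from 4 and 5, benzyl alcohol is added to 5 under the conditions of step 4 to give methyl (E)-3-(benzyloxy)acrylate F1, which is less hindered and can be used in larger excess. Cycloaddition with 4 under the conditions of step 5 should give the racemic endo-benzyloxy/exo-ester adduct, methyl (1S,5S,6S,7R)-7-(benzyloxy)-3-methyl-2-oxo-8-oxabicyclo[3.2.1]oct-3-ene-6-carboxylate F2 together with its enantiomer F3. The two are separated by preparative chromatography on a chiral stationary phase, and F2 is hydrogenated and debenzylated under the conditions of step 6, which returns the route to 10.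

2. Step 12. Removal of the concave C7–H next to the lithium alkoxide may be slow, and the aldolate may instead fragment by retro-aldol cleavage of C6–C7 or the freed C5 alkoxide may add back, so that ring opening is incomplete or unselective. The fallback replaces the anionic elimination by a Lewis-acid-triggered one. From 17, deprotonation with LDA in the presence of TMSCl (internal quench, THF, −78 °C) should give the C6-O-silylated silyl ketene acetal F4. A catalytic amount of TMSOTf (CH2Cl2, −78 °C) should then silylate the bridge oxygen, which is a far stronger Lewis base than the silyl ether oxygen at C6, and the ketene acetal expels it to give the ring-opened 5,6-bis(trimethylsilyl) ether F5. K2CO3 in methanol removes both silyl groups and returns the route to 18.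

3. Step 18. Acyl substitution at the ester, which is flanked by two silyloxy-bearing carbons, may be too slow, and the basic magnesium amide may instead cause β-elimination of a silyloxy group or epimerise C7. The fallback is a redox detour that avoids amide bases. From 24, DIBAL-H (CH2Cl2, −78 °C) should reduce the ester to the 7β-formyl compound F6. Methylmagnesium bromide (THF, −78 °C) adds to give the 7β-(1-hydroxyethyl) compound F7 as a carbinol mixture, and Dess–Martin oxidation returns the route to 26.

Further compounds
F1 | step 5 | methyl (E)-3-(benzyloxy)acrylate | COC(=O)/C=C/OCc1ccccc1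
F2 | step 5 | methyl (1S,5S,6S,7R)-7-(benzyloxy)-3-methyl-2-oxo-8-oxabicyclo[3.2.1]oct-3-ene-6-carboxylate | c1ccccc1CO[C@@H]1[C@@H](C(=O)OC)[C@@H]2C=C(C)C(=O)[C@H]1O2
F3 | step 5 | methyl (1R,5R,6R,7S)-7-(benzyloxy)-3-methyl-2-oxo-8-oxabicyclo[3.2.1]oct-3-ene-6-carboxylate (enantiomer of F2) | c1ccccc1CO[C@H]1[C@H](C(=O)OC)[C@H]2C=C(C)C(=O)[C@@H]1O2
F4 | step 12 | trimethylsilyl ketene acetal of 17 with C6–OTMS (bicyclic, bridge intact) | C[Si](C)(C)O[C@@H]1C(=C(OC)O[Si](C)(C)C)[C@@H]2C[C@H](C)[C@@](OC(C)(C)O3)(C3/C=C/C)[C@H]1O2
F5 | step 12 | 5,6-bis(trimethylsilyl) ether of 18 | C[Si](C)(C)O[C@@H]1C(C(=O)OC)=CC[C@H](C)[C@@](OC(C)(C)O2)(C2/C=C/C)[C@H]1O[Si](C)(C)C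
F6 | step 18 | 7β-formyl compound (aldehyde in place of the ester of 24) | CC[Si](CC)(CC)O[C@@H]1[C@@H](C=O)[C@@H](O[Si](C)(C)C(C)(C)C)C[C@H](C)[C@@](OC(C)(C)O2)(C2/C=C/C)[C@H]1O[Si](CC)(CC)CC
F7 | step 18 | 7β-(1-hydroxyethyl) compound (carbinol epimers) | CC[Si](CC)(CC)O[C@@H]1[C@@H](C(C)O)[C@@H](O[Si](C)(C)C(C)(C)C)C[C@H](C)[C@@](OC(C)(C)O2)(C2/C=C/C)[C@H]1O[Si](CC)(CC)CC
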